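**Retrosynthetic overview**
1. Last bond made (key step): the C7–OMe bond, by directed C–H methoxylation next to the C6 oxygen of a 6-hydroxy-2,3-dimethyl-1-arylnaphthalene held as its di-tert-butylsilanol ether; fluoride then cuts the tether and frees the C6–OH.
2. The C7 methoxy group is left off until then, so that ring B can close para to the lone C6 oxygen with no ipso attack and no regio-isomers.
3. Ring B (C2–C3 and C1–C8a bonds) is formed in one step from 1-(3-hydroxyphenyl)propan-2-one (ring A) and 1,2,3-trimethoxy-5-(prop-1-ynyl)benzene (ring C) by carbonyl–alkyne benzannulation.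
4. The aryl propyne comes from 5-bromo-1,2,3-trimethoxybenzene and but-2-ynoic acid by decarboxylative coupling.
5. Ring order: rings A and C are bought; ring B is the only ring formed.

Assumption: the target has no stereocentre and a freely rotating biaryl axis (ring C is symmetrical), so it is achiral and the structure as drawn is the only isomer to make; 1-(3-hydroxyphenyl)propan-2-one is taken as a catalogue chemical.

Locants C1–C8 in the text follow the 1-aryl-2,3-dimethylnaphthalene numbering (aryl on C1, methyls on C2 and C3, OH on C6, OMe on C7); systematic names number from the phenol carbon.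

**Step 1**
Reactants: 1 5-bromo-1,2,3-trimethoxybenzene; 2 but-2-ynoic acid
Product: 3 1,2,3-trimethoxy-5-(prop-1-yn-1-yl)benzene
Conditions: Pd(OAc)2 (2 mol%), XPhos (4 mol%), Cs2CO3 (1.5 equiv), THF, 80 °C
Reagents that add atoms: none
Why: Decarboxylative Sonogashira-type coupling: zerovalent palladium inserts into the C–Br bond, the caesium butynoate loses CO2 at divalent palladium to give the aryl(propynyl) complex, and reductive elimination gives the aryl propyne without handling propyne gas; no stereocentre is formed.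

**Step 2**
Reactants: 3 1,2,3-trimethoxy-5-(prop-1-yn-1-yl)benzene; 4 1-(3-hydroxyphenyl)propan-2-one
Product: 5 6,7-dimethyl-5-(3,4,5-trimethoxyphenyl)naphthalen-2-ol
Conditions: TiCl4 (2.2 equiv), CH2Cl2, −20 °C to rt; then H2O
Reagents that add atoms: none
Why: TiCl4-mediated carbonyl–alkyne benzannulation (formal [4+2]: alkyne–carbonyl addition, Friedel–Crafts closure, dehydration), a reaction type used with α-aryl ketones and 1-arylpropynes: the alkyne attacks the activated ketone through its methyl-bearing carbon, the aryl-stabilised vinyl cation is captured by ring A para to the titanium aryloxide oxygen (the site between oxygen and tether is crowded, and without a 4-methoxy group there is no ipso pathway), and loss of water aromatises ring B; no stereocentre remains.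

**Step 3**
Reactants: 5 6,7-dimethyl-5-(3,4,5-trimethoxyphenyl)naphthalen-2-ol
Product: 7 di-tert-butyl{[6,7-dimethyl-5-(3,4,5-trimethoxyphenyl)naphthalen-2-yl]oxy}silanol, via aryloxysilyl triflate 6 (not isolated)
Conditions: tBu2Si(OTf)2 (1.2 equiv), 2,6-lutidine (3 equiv), CH2Cl2, 0 °C; then H2O, THF, rt
Reagents that add atoms: di-tert-butylsilyl bis(trifluoromethanesulfonate), CC(C)(C)[Si](OS(=O)(=O)C(F)(F)F)(OS(=O)(=O)C(F)(F)F)C(C)(C)C; water, O
Why: Standard O-silylation of a phenol by a silyl bis-triflate (the tert-butyl groups stop a second aryloxide from adding), then hydrolysis of the remaining Si–OTf bond to a hindered silanol that does not condense; no stereocentre is formed.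

**Step 4**
Reactants: 7 di-tert-butyl{[6,7-dimethyl-5-(3,4,5-trimethoxyphenyl)naphthalen-2-yl]oxy}silanol
Product: 9 3-methoxy-6,7-dimethyl-5-(3,4,5-trimethoxyphenyl)naphthalen-2-ol, via methoxylated silanol 8 (not isolated)
Conditions: Pd(OPiv)2 (10 mol%), PhI(OAc)2 (2 equiv), MeOH/PhMe 1:2, 80 °C; aq Na2S2O3 wash; then Bu4NF (3 equiv), THF, rt; H2O
Reagents that add atoms: methanol, CO
Why: Proposed new method: silanol-directed Pd-catalysed ortho C–H methoxylation with traceless removal of the tether, no stereocentre formed; the Si–OH group binds divalent palladium and pivalate-assisted C–H cleavage gives the six-membered palladacycle at the β position C7 (C5 is disfavoured by the peri C4–H and the bulky tBu2Si unit), PhI(OAc)2 in methanol oxidises this to a tetravalent palladium methoxide and C–OMe reductive elimination makes the C7–O bond, and because the aryl methyl ether, unlike the aryl acetate of the known reaction, cannot close onto silicon, fluoride then frees O6 as the phenol with O7 already methylated; closest known reaction types are the silanol-directed Pd-catalysed C–H acetoxylation of phenols to silylene-protected catechols with PhI(OAc)2 and the Pd-catalysed directed C–H methoxylation in methanol with nitrogen directing groups.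

**Compound list** (all compounds are achiral; no stereodescriptors apply)
1 | 5-bromo-1,2,3-trimethoxybenzene | COc1cc(Br)cc(OC)c1OC | starting material
2 | but-2-ynoic acid | CC#CC(=O)O | starting material
3 | 1,2,3-trimethoxy-5-(prop-1-yn-1-yl)benzene | CC#Cc1cc(OC)c(OC)c(OC)c1 | intermediate
4 | 1-(3-hydroxyphenyl)propan-2-one | CC(=O)Cc1cccc(O)c1 | starting material
5 | 6,7-dimethyl-5-(3,4,5-trimethoxyphenyl)naphthalen-2-ol | Cc1cc2cc(O)ccc2c(-c2cc(OC)c(OC)c(OC)c2)c1C | intermediate
6 | di-tert-butyl{[6,7-dimethyl-5-(3,4,5-trimethoxyphenyl)naphthalen-2-yl]oxy}silyl trifluoromethanesulfonate (not isolated) | Cc1cc2cc(O[Si](OS(=O)(=O)C(F)(F)F)(C(C)(C)C)C(C)(C)C)ccc2c(-c2cc(OC)c(OC)c(OC)c2)c1C | intermediate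
7 | di-tert-butyl{[6,7-dimethyl-5-(3,4,5-trimethoxyphenyl)naphthalen-2-yl]oxy}silanol | Cc1cc2cc(O[Si](O)(C(C)(C)C)C(C)(C)C)ccc2c(-c2cc(OC)c(OC)c(OC)c2)c1C | intermediate
8 | di-tert-butyl{[3-methoxy-6,7-dimethyl-5-(3,4,5-trimethoxyphenyl)naphthalen-2-yl]oxy}silanol (not isolated) | Cc1cc2cc(O[Si](O)(C(C)(C)C)C(C)(C)C)c(OC)cc2c(-c2cc(OC)c(OC)c(OC)c2)c1C | intermediate
9 | 3-methoxy-6,7-dimethyl-5-(3,4,5-trimethoxyphenyl)naphthalen-2-ol | COc1cc2c(-c3cc(OC)c(OC)c(OC)c3)c(C)c(C)cc2cc1O | target

**Totals**
Total step count: 4. Longest linear sequence: 4 steps (1 → 3 → 5 → 7 → 9).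

**Three steps most likely to fail, highest risk first**

Step 4 (the proposed new step). The risks are C–OAc instead of C–OMe reductive elimination (the acetate then closes onto silicon and the O6/O7 distinction is lost), slow methanolysis of the silanol, and some palladation at C5. The fallback uses known chemistry only; it sets out from 5 and comes back at 9, so steps 3 and 4 are not needed. Naphthol 5 is protected with MOMCl/iPr2NEt in CH2Cl2 as 6-(methoxymethoxy)-2,3-dimethyl-1-(3,4,5-trimethoxyphenyl)naphthalene F1. Directed ortho-lithiation with n-BuLi in THF (0 °C to rt), which for 2-(methoxymethoxy)naphthalenes goes to the β position next to the acetal, and quench with B(OMe)3 give dimethyl [3-(methoxymethoxy)-6,7-dimethyl-8-(3,4,5-trimethoxyphenyl)naphthalen-2-yl]boronate F2. This is oxidised in the same flask with H2O2/aq NaOH to 3-(methoxymethoxy)-6,7-dimethyl-8-(3,4,5-trimethoxyphenyl)naphthalen-2-ol F3. MeI/K2CO3 in acetone then gives 7-methoxy-6-(methoxymethoxy)-2,3-dimethyl-1-(3,4,5-trimethoxyphenyl)naphthalene F4, and HCl in MeOH removes the acetal to give 9.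

Step 2. The ketone is less electrophilic than the aldehydes usually used, the free phenol ties up one equivalent of TiCl4 and liberates HCl, and the naphthol product is itself nucleophilic. The fallback replaces the benzannulation by acetylide addition, iodocyclisation and cross-coupling. It sets out from 4 and comes back at 5. It also uses 5-ethynyl-1,2,3-trimethoxybenzene, which is bought or taken from the step 1 fallback. Ketone 4 is silylated (TBSCl, imidazole, DMF) to 1-{3-[(tert-butyldimethylsilyl)oxy]phenyl}propan-2-one F5. The cerium acetylide of the alkyne (n-BuLi, then CeCl3, THF, −78 °C, to suppress enolisation) adds to give racemic 1-{3-[(tert-butyldimethylsilyl)oxy]phenyl}-2-methyl-4-(3,4,5-trimethoxyphenyl)but-3-yn-2-ol F6. I2/NaHCO3 in MeCN effects 6-endo-dig iodocyclisation para to the silyl ether, and dehydration gives tert-butyl{[6-iodo-7-methyl-5-(3,4,5-trimethoxyphenyl)naphthalen-2-yl]oxy}dimethylsilane F7. Suzuki methylation (trimethylboroxine, Pd(OAc)2/SPhos, K3PO4, dioxane, 100 °C) gives tert-butyl{[6,7-dimethyl-5-(3,4,5-trimethoxyphenyl)naphthalen-2-yl]oxy}dimethylsilane F8, and Bu4NF in THF gives 5.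

Step 1. Protodecarboxylation of the butynoate to propyne (lost as gas) and slow oxidative addition to the electron-rich bromide can lower the yield. The fallback makes the C(sp)–CH3 bond last, by acetylide alkylation. It sets out from 1 and comes back at 3. Sonogashira coupling of 1 with ethynyltrimethylsilane (PdCl2(PPh3)2, CuI, Et3N, 70 °C) gives trimethyl[(3,4,5-trimethoxyphenyl)ethynyl]silane F9. K2CO3 in MeOH gives 5-ethynyl-1,2,3-trimethoxybenzene F10, and n-BuLi (THF, −78 °C) followed by MeI gives 3.

**Further compounds**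
F1 | step 4 | 6-(methoxymethoxy)-2,3-dimethyl-1-(3,4,5-trimethoxyphenyl)naphthalene | COCOc1ccc2c(-c3cc(OC)c(OC)c(OC)c3)c(C)c(C)cc2c1
F2 | step 4 | dimethyl [3-(methoxymethoxy)-6,7-dimethyl-8-(3,4,5-trimethoxyphenyl)naphthalen-2-yl]boronate | COCOc1cc2cc(C)c(C)c(-c3cc(OC)c(OC)c(OC)c3)c2cc1B(OC)OC
F3 | step 4 | 3-(methoxymethoxy)-6,7-dimethyl-8-(3,4,5-trimethoxyphenyl)naphthalen-2-ol | COCOc1cc2cc(C)c(C)c(-c3cc(OC)c(OC)c(OC)c3)c2cc1O
F4 | step 4 | 7-methoxy-6-(methoxymethoxy)-2,3-dimethyl-1-(3,4,5-trimethoxyphenyl)naphthalene | COCOc1cc2cc(C)c(C)c(-c3cc(OC)c(OC)c(OC)c3)c2cc1OC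
F5 | step 2 | 1-{3-[(tert-butyldimethylsilyl)oxy]phenyl}propan-2-one | CC(=O)Cc1cccc(O[Si](C)(C)C(C)(C)C)c1
F6 | step 2 | 1-{3-[(tert-butyldimethylsilyl)oxy]phenyl}-2-methyl-4-(3,4,5-trimethoxyphenyl)but-3-yn-2-ol (racemic) | CC(O)(Cc1cccc(O[Si](C)(C)C(C)(C)C)c1)C#Cc1cc(OC)c(OC)c(OC)c1
F7 | step 2 | tert-butyl{[6-iodo-7-methyl-5-(3,4,5-trimethoxyphenyl)naphthalen-2-yl]oxy}dimethylsilane | Cc1cc2cc(O[Si](C)(C)C(C)(C)C)ccc2c(-c2cc(OC)c(OC)c(OC)c2)c1I
F8 | step 2 | tert-butyl{[6,7-dimethyl-5-(3,4,5-trimethoxyphenyl)naphthalen-2-yl]oxy}dimethylsilane | Cc1cc2cc(O[Si](C)(C)C(C)(C)C)ccc2c(-c2cc(OC)c(OC)c(OC)c2)c1C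
F9 | step 1 | trimethyl[(3,4,5-trimethoxyphenyl)ethynyl]silane | COc1cc(C#C[Si](C)(C)C)cc(OC)c1OC
F10 | step 1 | 5-ethynyl-1,2,3-trimethoxybenzene | C#Cc1cc(OC)c(OC)c(OC)c1
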